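**Retrosynthetic overview**

1. The target is (2S)-6-geranyl-5,7-dihydroxy-3′,4′-dimethoxyflavanone. The plan rests on ring A, where C8a carries the ring oxygen O1 and the neighbouring C4a carries the C4 carbonyl, with the C5 oxygen beside C4a able to polarise an aryne across C4a–C8a.
2. Ring C is opened at O1–C2 (asymmetric oxa-Michael) to the 2′-hydroxychalcone, after loss of the two MOM ethers.
3. The chalcone is cut at C8a–O1 and C4a–C4: a C4a–C8a aryne inserts into the carboxyl C–O bond of 3,4-dimethoxycinnamic acid.
4. The silylaryl triflate comes from phloroglucinol by geranylation between two MOM ethers and carbamate-directed ortho-silylation of a phenol whose two ortho positions are equivalent.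
5. Ring order: rings A and B are bought (phloroglucinol, cinnamic acid); only ring C is built, in step 9.

Key step: step 8

Remarks on the chemistry: "geranyl" means (2E)-3,7-dimethylocta-2,6-dien-1-yl. The thiourea pseudo-enantiomer (quinine- or quinidine-derived) that delivers the 2S flavanone is assigned by a trial run.

**Route**

Step 1
Reactants: 1 phloroglucinol; 2 chloromethyl methyl ether
Product: 3 3,5-bis(methoxymethoxy)phenol
Conditions: MOMCl (2.0 equiv), i-Pr2NEt, CH2Cl2/DMF, 0 °C → rt; chromatography
Reagents that add atoms: chloromethyl methyl ether, COCCl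
Why: Statistical O-alkylation of the symmetric triol should give the bis-ether as the main component at two equivalents; the mono-ether is separable and can be resubmitted.

Step 2
Reactants: 3 3,5-bis(methoxymethoxy)phenol; 4 chlorotriisopropylsilane
Product: 5 [3,5-bis(methoxymethoxy)phenoxy]triisopropylsilane
Conditions: TIPSCl, imidazole, DMF, rt
Reagents that add atoms: chlorotriisopropylsilane, CC(C)[Si](Cl)(C(C)C)C(C)C
Why: Standard phenol silylation; the bulky, weakly coordinating TIPS ether is chosen so that it neither directs lithiation nor migrates in step 3.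

Step 3
Reactants: 5 [3,5-bis(methoxymethoxy)phenoxy]triisopropylsilane; 6 geranyl bromide
Product: 9 [4-geranyl-3,5-bis(methoxymethoxy)phenoxy]triisopropylsilane, via aryllithium 7 (not isolated), via arylcopper 8 (not isolated)
Conditions: n-BuLi (1.1 equiv), THF, 0 °C; CuBr·SMe2 (1.1 equiv), −40 °C; geranyl bromide, −40 °C → rt
Reagents that add atoms: geranyl bromide, BrC/C=C(\C)CCC=C(C)C
Why: Directed ortho-metalation should occur at the carbon flanked by both MOM ethers, and the arylcopper should then undergo SN2 allylation at the primary carbon, keeping the E-alkene and avoiding SN2′ attack at the tertiary terminus.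

Step 4
Reactants: 9 [4-geranyl-3,5-bis(methoxymethoxy)phenoxy]triisopropylsilane
Product: 10 4-geranyl-3,5-bis(methoxymethoxy)phenol
Conditions: n-Bu4NF, THF, 0 °C
Reagents that add atoms: none
Why: Fluoride cleavage of the aryl silyl ether; MOM ethers and the diene are inert, and the phenol obtained has two equivalent ortho positions.

Step 5
Reactants: 10 4-geranyl-3,5-bis(methoxymethoxy)phenol; 11 isopropyl isocyanate
Product: 12 4-geranyl-3,5-bis(methoxymethoxy)phenyl N-isopropylcarbamate
Conditions: i-PrNCO, Et3N (cat.), CH2Cl2, rt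
Reagents that add atoms: isopropyl isocyanate, CC(C)N=C=O
Why: Base-catalysed addition of the phenol to the isocyanate gives a carbamate that is a strong ortho-directing group and can later be removed under mild basic conditions.

Step 6
Reactants: 12 4-geranyl-3,5-bis(methoxymethoxy)phenyl N-isopropylcarbamate; 13 chlorotrimethylsilane
Product: 17 4-geranyl-3,5-bis(methoxymethoxy)-2-(trimethylsilyl)phenyl N-isopropylcarbamate, via N-silyl carbamate 14 (not isolated), via ortho-lithiated carbamate 15 (not isolated), via C-silylated N-silyl carbamate 16 (not isolated)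
Conditions: TBSOTf (1.1 equiv), TMEDA, Et2O, 0 °C → rt; n-BuLi, TMEDA, −78 °C; TMSCl, −78 °C → rt; aq NH4Cl
Reagents that add atoms: chlorotrimethylsilane, C[Si](C)(C)Cl
Why: Snieckus-type directed ortho-metalation: after in-flask N-silylation masks the N–H, lithiation should take place at the ring carbon between the carbamate and a MOM ether (both ortho sites are equivalent), and TMSCl traps the anion at −78 °C before any anionic Fries shift; aqueous work-up hydrolyses the N–Si bond.

Step 7
Reactants: 17 4-geranyl-3,5-bis(methoxymethoxy)-2-(trimethylsilyl)phenyl N-isopropylcarbamate; 18 N-phenylbis(trifluoromethanesulfonimide)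
Product: 20 4-geranyl-3,5-bis(methoxymethoxy)-2-(trimethylsilyl)phenyl trifluoromethanesulfonate, via silylphenol 19 (not isolated)
Conditions: DBU, Et2NH, MeCN, 40 °C; then PhNTf2, rt
Reagents that add atoms: N-phenylbis(trifluoromethanesulfonimide), O=S(=O)(N(c1ccccc1)S(=O)(=O)C(F)(F)F)C(F)(F)F
Why: E1cB cleavage of the N–H carbamate expels isopropyl isocyanate (trapped by Et2NH as a urea), and the phenoxide is triflated in the same flask under conditions that leave the aryl–silicon bond, MOM ethers and diene untouched.

Step 8
Reactants: 20 4-geranyl-3,5-bis(methoxymethoxy)-2-(trimethylsilyl)phenyl trifluoromethanesulfonate; 21 (E)-3,4-dimethoxycinnamic acid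
Product: 24 (E)-1-[3-geranyl-6-hydroxy-2,4-bis(methoxymethoxy)phenyl]-3-(3,4-dimethoxyphenyl)prop-2-en-1-one, via cesium 3,4-dimethoxycinnamate 22 (not isolated), via aryne 23 (not isolated)
Conditions: 21 (1.5 equiv), Cs2CO3 (0.75 equiv), MeOH, rt, evaporate, dry (PhMe azeotrope); then 20, CsF (3 equiv), THF, 110 °C (sealed tube); aq NH4Cl, 0 °C
Reagents that add atoms: (E)-3,4-dimethoxycinnamic acid, COc1ccc(/C=C/C(=O)O)cc1OC
Why: Fluoride attacks silicon of 20 and triflate leaves to give aryne 23 across C4a–C8a; the carboxylate oxygen of 22 adds to C8a and the aryl anion left at C4a attacks the ester carbonyl through a transient four-membered alkoxide that opens to the phenoxide of the aryl ketone, so O1–C8a and C4–C4a form in one operation. The closest known reaction type is the fluoride-triggered insertion of arynes into the C–O bond of carboxylic acids to give ortho-hydroxyaryl ketones. No ring is closed (the four-membered alkoxide is only an intermediate) and no stereocentre is formed. The step needs regiocontrol on the unsymmetrical aryne: the C5 MOM ether beside C4a distorts the aryne so that oxygen enters at the remote, less hindered C8a and the charge develops at C4a next to the inductively withdrawing oxygen. It also needs the open chalcone to persist: the acid is used as its dry cesium salt so that the product rests as the cesium phenoxide, which cannot close to the flavanone without a proton donor, and it is protonated only in the cold quench. The 6- versus 8-geranyl question does not arise, because the two ortho positions of phenol 10 were equivalent when silicon was placed.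

Step 9
Reactants: 24 (E)-1-[3-geranyl-6-hydroxy-2,4-bis(methoxymethoxy)phenyl]-3-(3,4-dimethoxyphenyl)prop-2-en-1-one
Product: 25 (2S)-6-geranyl-5,7-bis(methoxymethoxy)-3′,4′-dimethoxyflavanone
Conditions: 9-amino(9-deoxy)epi-quinine or 9-amino(9-deoxy)epi-quinidine N′-[3,5-bis(trifluoromethyl)phenyl]thiourea (10 mol %, the pseudo-enantiomer that furnishes the 2S flavanone), PhMe, 0 °C → rt; stopped before equilibration
Reagents that add atoms: none
Why: Organocatalytic asymmetric intramolecular oxa-Michael addition (6-endo-trig): the quinuclidine nitrogen activates the phenol while the thiourea hydrogen-bonds the enone carbonyl, and the chiral pocket should deliver oxygen to the Si face of C-β to set C2 as S; the reaction is quenched by filtration through silica before retro-Michael erodes the ee.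

Step 10
Reactants: 25 (2S)-6-geranyl-5,7-bis(methoxymethoxy)-3′,4′-dimethoxyflavanone
Product: 26 (2S)-6-geranyl-5,7-dihydroxy-3′,4′-dimethoxyflavanone (CNP0268555.1)
Conditions: 3 M aq HCl, MeOH, 40 °C
Reagents that add atoms: none
Why: Acid-catalysed acetal solvolysis should remove the C5 MOM ether first (peri to the carbonyl) and then the C7 one; the resulting 5-OH···O=C4 hydrogen bond disfavours ring opening, so C2 should be retained, and dilute acid at this temperature should spare the trisubstituted alkenes.

**Compound list**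

1 | phloroglucinol | Oc1cc(O)cc(O)c1 | starting material
2 | chloromethyl methyl ether | COCCl | starting material
3 | 3,5-bis(methoxymethoxy)phenol | COCOc1cc(O)cc(OCOC)c1 | intermediate
4 | chlorotriisopropylsilane | CC(C)[Si](Cl)(C(C)C)C(C)C | starting material
5 | [3,5-bis(methoxymethoxy)phenoxy]triisopropylsilane | COCOc1cc(O[Si](C(C)C)(C(C)C)C(C)C)cc(OCOC)c1 | intermediate
6 | geranyl bromide | BrC/C=C(\C)CCC=C(C)C | starting material
7 | aryllithium (lithium between the two MOM ethers of 5) | COCOc1cc(O[Si](C(C)C)(C(C)C)C(C)C)cc(OCOC)c1[Li] | intermediate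
8 | arylcopper (copper in place of lithium in 7) | COCOc1cc(O[Si](C(C)C)(C(C)C)C(C)C)cc(OCOC)c1[Cu] | intermediate
9 | [4-geranyl-3,5-bis(methoxymethoxy)phenoxy]triisopropylsilane | COCOc1cc(O[Si](C(C)C)(C(C)C)C(C)C)cc(OCOC)c1C/C=C(\C)CCC=C(C)C | intermediate
10 | 4-geranyl-3,5-bis(methoxymethoxy)phenol | COCOc1cc(O)cc(OCOC)c1C/C=C(\C)CCC=C(C)C | intermediate
11 | isopropyl isocyanate | CC(C)N=C=O | starting material
12 | 4-geranyl-3,5-bis(methoxymethoxy)phenyl N-isopropylcarbamate | COCOc1cc(OC(=O)NC(C)C)cc(OCOC)c1C/C=C(\C)CCC=C(C)C | intermediate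
13 | chlorotrimethylsilane | C[Si](C)(C)Cl | starting material
14 | N-(tert-butyldimethylsilyl) derivative of 12 | COCOc1cc(OC(=O)N(C(C)C)[Si](C)(C)C(C)(C)C)cc(OCOC)c1C/C=C(\C)CCC=C(C)C | intermediate
15 | 14 lithiated at C2 (between carbamate and MOM ether) | COCOc1cc(OC(=O)N(C(C)C)[Si](C)(C)C(C)(C)C)c([Li])c(OCOC)c1C/C=C(\C)CCC=C(C)C | intermediate
16 | N-(tert-butyldimethylsilyl) derivative of 17 | COCOc1cc(OC(=O)N(C(C)C)[Si](C)(C)C(C)(C)C)c([Si](C)(C)C)c(OCOC)c1C/C=C(\C)CCC=C(C)C | intermediate
17 | 4-geranyl-3,5-bis(methoxymethoxy)-2-(trimethylsilyl)phenyl N-isopropylcarbamate | COCOc1cc(OC(=O)NC(C)C)c([Si](C)(C)C)c(OCOC)c1C/C=C(\C)CCC=C(C)C | intermediate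
18 | N-phenylbis(trifluoromethanesulfonimide) | O=S(=O)(N(c1ccccc1)S(=O)(=O)C(F)(F)F)C(F)(F)F | starting material
19 | 4-geranyl-3,5-bis(methoxymethoxy)-2-(trimethylsilyl)phenol | COCOc1cc(O)c([Si](C)(C)C)c(OCOC)c1C/C=C(\C)CCC=C(C)C | intermediate
20 | 4-geranyl-3,5-bis(methoxymethoxy)-2-(trimethylsilyl)phenyl trifluoromethanesulfonate | COCOc1cc(OS(=O)(=O)C(F)(F)F)c([Si](C)(C)C)c(OCOC)c1C/C=C(\C)CCC=C(C)C | intermediate
21 | (E)-3,4-dimethoxycinnamic acid | COc1ccc(/C=C/C(=O)O)cc1OC | starting material
22 | cesium (E)-3,4-dimethoxycinnamate | COc1ccc(/C=C/C(=O)[O-])cc1OC.[Cs+] | intermediate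
23 | 4-geranyl-3,5-bis(methoxymethoxy)benzyne (aryne across the former C–Si and C–OTf carbons) | COCOC1=CC#CC(OCOC)=C1C/C=C(\C)CCC=C(C)C | intermediate
24 | (E)-1-[3-geranyl-6-hydroxy-2,4-bis(methoxymethoxy)phenyl]-3-(3,4-dimethoxyphenyl)prop-2-en-1-one | COCOc1cc(O)c(C(=O)/C=C/c2ccc(OC)c(OC)c2)c(OCOC)c1C/C=C(\C)CCC=C(C)C | intermediate
25 | (2S)-6-geranyl-5,7-bis(methoxymethoxy)-3′,4′-dimethoxyflavanone | COc1ccc([C@@H]2CC(=O)c3c(cc(OCOC)c(C/C=C(\C)CCC=C(C)C)c3OCOC)O2)cc1OC | intermediate
26 | (2S)-6-geranyl-5,7-dihydroxy-3′,4′-dimethoxyflavanone | COc1ccc([C@@H]2CC(=O)c3c(cc(O)c(C/C=C(\C)CCC=C(C)C)c3O)O2)cc1OC | target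

**Step count**

Total steps: 10. Longest linear sequence: 10 (from phloroglucinol).

**Steps most likely to fail**

Step 8. The aryl anion may be protonated before acyl transfer, stopping at the aryl ester. The phenoxide may also close onward to racemic flavanone if a proton donor is present, or the aryne may be consumed by ene-type reactions with the diene. The fallback sets out from carbamate 12 and replaces aryne insertion by directed ortho-acylation and aldol condensation. Carbamate 12 is N-silylated and lithiated as in step 6 to aryllithium 15, which is quenched with N-methoxy-N-methylacetamide. This gives the N-silylated 2-acetyl-4-geranyl-3,5-bis(methoxymethoxy)phenyl N-isopropylcarbamate F1 and, after aqueous work-up, 2-acetyl-4-geranyl-3,5-bis(methoxymethoxy)phenyl N-isopropylcarbamate F2. DBU/Et2NH in MeCN should remove the carbamate to give 1-[3-geranyl-6-hydroxy-2,4-bis(methoxymethoxy)phenyl]ethanone F3. Claisen–Schmidt condensation with 3,4-dimethoxybenzaldehyde (KOH, EtOH, rt, cold acidification) returns to the route at chalcone 24.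

Step 9. Facial discrimination may be poor on this 6′-alkoxy chalcone, and reversible retro-oxa-Michael opening may erode the ee. The fallback sets out from chalcone 24 and replaces asymmetric catalysis by resolution. NaOAc in refluxing EtOH should give racemic 6-geranyl-5,7-bis(methoxymethoxy)-3′,4′-dimethoxyflavanone F4. Preparative HPLC on an amylose tris(3,5-dimethylphenylcarbamate) phase separates the enantiomers and returns to the route at 25. The (2R)-6-geranyl-5,7-bis(methoxymethoxy)-3′,4′-dimethoxyflavanone F5 is re-equilibrated to the racemate with base and recycled.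

Step 10. Acid may cyclise the geranyl chain onto a neighbouring phenol, add solvent across the trisubstituted alkenes, or open ring C and scramble C2. The fallback sets out from 25 and replaces protic solvolysis by acetal-to-silyl-ether exchange under buffered aprotic conditions. TESOTf with 2,2′-bipyridyl in CH2Cl2 at 0 °C should convert both aryl MOM ethers into (2S)-6-geranyl-3′,4′-dimethoxy-5,7-bis(triethylsilyloxy)flavanone F6. Desilylation with n-Bu4NF buffered with AcOH in THF at 0 °C returns to the route at target 26.

**Further compounds**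

F1 | step 8 | 2-acetyl-4-geranyl-3,5-bis(methoxymethoxy)phenyl N-(tert-butyldimethylsilyl)-N-isopropylcarbamate | CC(=O)c1c(OC(=O)N(C(C)C)[Si](C)(C)C(C)(C)C)cc(OCOC)c(C/C=C(\C)CCC=C(C)C)c1OCOC
F2 | step 8 | 2-acetyl-4-geranyl-3,5-bis(methoxymethoxy)phenyl N-isopropylcarbamate | CC(=O)c1c(OC(=O)NC(C)C)cc(OCOC)c(C/C=C(\C)CCC=C(C)C)c1OCOC
F3 | step 8 | 1-[3-geranyl-6-hydroxy-2,4-bis(methoxymethoxy)phenyl]ethanone | CC(=O)c1c(O)cc(OCOC)c(C/C=C(\C)CCC=C(C)C)c1OCOC
F4 | step 9 | racemic 6-geranyl-5,7-bis(methoxymethoxy)-3′,4′-dimethoxyflavanone | COc1ccc(C2CC(=O)c3c(cc(OCOC)c(C/C=C(\C)CCC=C(C)C)c3OCOC)O2)cc1OC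
F5 | step 9 | (2R)-6-geranyl-5,7-bis(methoxymethoxy)-3′,4′-dimethoxyflavanone | COc1ccc([C@H]2CC(=O)c3c(cc(OCOC)c(C/C=C(\C)CCC=C(C)C)c3OCOC)O2)cc1OC
F6 | step 10 | (2S)-6-geranyl-3′,4′-dimethoxy-5,7-bis(triethylsilyloxy)flavanone | COc1ccc([C@@H]2CC(=O)c3c(cc(O[Si](CC)(CC)CC)c(C/C=C(\C)CCC=C(C)C)c3O[Si](CC)(CC)CC)O2)cc1OC
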